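The synthesis rests on disconnecting the O–C6 bond of the 1,2-dioxane (ring O1–O2–C3–C4–C5–C6; atoms numbered along the acid chain, C1 = CO2H). The quaternary ring carbon C6 carries one peroxide oxygen and stands 1,4 to C3, the other oxygen-bearing ring carbon, so a hydroperoxide on C3 can open a C6–C7 epoxide at C6 in the 6-exo mode. This one operation closes the ring, makes the C6–O bond and sets the quaternary stereocentre by inversion of a catalyst-made epoxide. Its precursor is an open-chain (3S,4S)-3-hydroperoxide with an allyl group on C3 and the (6R,7R) trans-epoxide, released in the flask from its 2-methoxyprop-2-yl peroxyketal.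

Key step: step 14

Remark: atom labels C1–C16 used below are those of the target acid (C3, C6 ring carbons on oxygen; C4, C8 methyl-bearing stereocentres; C9–C16 methylene chain).
Remark: C8 is taken from commercial (S)-3-bromo-2-methylpropan-1-ol, the bromide of reduced methyl (R)-3-hydroxy-2-methylpropanoate. Its bromomethyl carbon becomes C9 and its hydroxymethyl carbon C7, the mapping that gives (8R).
Remark: the C3 alcohol is made as the (R), 3,4-anti isomer because the peroxide enters with inversion. 2-Methoxyprop-2-yl hydroperoxide is not a catalogue item and is made in step 11.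

Step 1
Reactants: 1 (S)-3-bromo-2-methylpropan-1-ol
Product: 2 (S)-(3-bromo-2-methylpropoxy)(tert-butyl)dimethylsilane
Conditions: TBSCl, imidazole, CH2Cl2, 0 °C → rt
Reagents that add atoms: tert-butyldimethylsilyl chloride, CC(C)(C)[Si](C)(C)Cl
Why: Standard silyl ether formation masks the alcohol, so the coupling in step 2 cannot pass through a bromo alkoxide that could close to achiral 3-methyloxetane and erode the C8 configuration.

Step 2
Reactants: 3 (7-bromoheptyl)benzene; 2 (S)-(3-bromo-2-methylpropoxy)(tert-butyl)dimethylsilane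
Product: 6 (R)-2-methyl-10-phenyldecan-1-ol, via Grignard reagent 4 (not isolated), via silyl ether 5 (not isolated)
Conditions: 3, Mg, THF, 40 °C; then 2, Li2CuCl4 (3 mol%), NMP, THF, 0 °C → rt; then HCl, MeOH, rt
Reagents that add atoms: none
Why: Copper-catalysed sp3–sp3 cross-coupling of a primary alkyl Grignard reagent with a primary alkyl bromide joins C9 to C10 without touching the C8 stereocentre, and the methanolic acid work-up removes the silyl ether.

Step 3
Reactants: 6 (R)-2-methyl-10-phenyldecan-1-ol; 7 ethyl 2-(triphenylphosphoranylidene)propanoate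
Product: 9 ethyl (R,E)-2,4-dimethyl-12-phenyldodec-2-enoate, via aldehyde 8 (not isolated)
Conditions: TEMPO (10 mol%), PhI(OAc)2, CH2Cl2, rt; then 7, rt → 40 °C
Reagents that add atoms: none
Why: Nitroxyl-catalysed oxidation gives the epimerisable α-methyl aldehyde, which is trapped in the same flask by the stabilised ylide in an E-selective Wittig olefination that builds the C6=C7 alkene.

Step 4
Reactants: 9 ethyl (R,E)-2,4-dimethyl-12-phenyldodec-2-enoate
Product: 10 (R,E)-2,4-dimethyl-12-phenyldodec-2-en-1-ol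
Conditions: i-Bu2AlH, CH2Cl2, −78 °C → 0 °C
Reagents that add atoms: none
Why: 1,2-Reduction of the enoate with an aluminium hydride should give the allylic alcohol without touching the alkene geometry.

Step 5
Reactants: 10 (R,E)-2,4-dimethyl-12-phenyldodec-2-en-1-ol
Product: 11 [(9R,10E)-12-bromo-9,11-dimethyldodec-10-en-1-yl]benzene
Conditions: CBr4, PPh3, CH2Cl2, 0 °C
Reagents that add atoms: carbon tetrabromide, BrC(Br)(Br)Br
Why: The Appel reaction converts the primary allylic alcohol into the bromide under neutral conditions, so the E geometry and C8 are retained.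

Step 6
Reactants: 12 (R)-4-benzyl-3-propionyloxazolidin-2-one; 11 [(9R,10E)-12-bromo-9,11-dimethyldodec-10-en-1-yl]benzene
Product: 14 (R)-4-benzyl-3-[(2S,4E,6R)-2,4,6-trimethyl-14-phenyltetradec-4-enoyl]oxazolidin-2-one, via sodium enolate 13 (not isolated)
Conditions: 12 (1.5 equiv), NaN(SiMe3)2, THF, −78 °C; then 11, −78 → −45 °C
Reagents that add atoms: none
Why: In this Evans alkylation the chelated Z-enolate is attacked by the reactive allylic bromide on the face opposite the benzyl group, which forms C4–C5 and sets C4 as S.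

Step 7
Reactants: 14 (R)-4-benzyl-3-[(2S,4E,6R)-2,4,6-trimethyl-14-phenyltetradec-4-enoyl]oxazolidin-2-one
Product: 15 (2S,4E,6R)-2,4,6-trimethyl-14-phenyltetradec-4-en-1-ol
Conditions: LiBH4, H2O (1 equiv), Et2O, 0 °C
Reagents that add atoms: none
Why: Reductive cleavage of the imide by borohydride attack at the exocyclic carbonyl should give the primary alcohol and release the auxiliary without epimerising C4.

Step 8
Reactants: 15 (2S,4E,6R)-2,4,6-trimethyl-14-phenyltetradec-4-en-1-ol
Product: 16 (2S,4E,6R)-2,4,6-trimethyl-14-phenyltetradec-4-enal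
Conditions: TEMPO (10 mol%), PhI(OAc)2, CH2Cl2, rt
Reagents that add atoms: none
Why: Base-free nitroxyl-catalysed oxidation stops at the aldehyde and should leave the α-stereocentre C4 and the alkene untouched; the aldehyde is used at once.

Step 9
Reactants: 16 (2S,4E,6R)-2,4,6-trimethyl-14-phenyltetradec-4-enal
Product: 18 (4R,5S,7E,9R)-5,7,9-trimethyl-17-phenylheptadeca-1,7-dien-4-ol, via borinate ester 17 (not isolated)
Conditions: allylMgBr, (+)-Ipc2BOMe [from (−)-α-pinene], Et2O, 0 °C → rt; then 16, −78 °C; then NaOH, H2O2, 0 °C → rt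
Reagents that add atoms: allylmagnesium bromide, C=CC[Mg]Br
Why: Brown allylboration through a chair-like six-membered transition state delivers allyl to the Re face under reagent control, which should override the small Felkin bias of this α-methyl aldehyde and set C3 as R (3,4-anti).

Step 10
Reactants: 18 (4R,5S,7E,9R)-5,7,9-trimethyl-17-phenylheptadeca-1,7-dien-4-ol
Product: 19 (4R,5S,7E,9R)-5,7,9-trimethyl-17-phenylheptadeca-1,7-dien-4-yl methanesulfonate
Conditions: MsCl, Et3N, CH2Cl2, 0 °C
Reagents that add atoms: methanesulfonyl chloride, CS(=O)(=O)Cl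
Why: Mesylation through the small sulfene electrophile should work on the hindered secondary alcohol, retains the C3 configuration and gives a storable leaving group.

Step 11
Reactants: 20 2,3-dimethylbut-2-ene
Product: 21 2-methoxyprop-2-yl hydroperoxide
Conditions: O3, MeOH–CH2Cl2, −78 °C
Reagents that add atoms: ozone, [O-][O+]=O; methanol, CO
Why: In this ozonolysis methanol traps the carbonyl oxide from the tetrasubstituted alkene, giving the hydroperoxy ketal and acetone.

Step 12
Reactants: 19 (4R,5S,7E,9R)-5,7,9-trimethyl-17-phenylheptadeca-1,7-dien-4-yl methanesulfonate; 21 2-methoxyprop-2-yl hydroperoxide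
Product: 22 (4S,5S,7E,9R)-4-[(2-methoxypropan-2-yl)peroxy]-5,7,9-trimethyl-17-phenylheptadeca-1,7-diene
Conditions: CsOH·H2O, DMF, 0 °C → rt
Reagents that add atoms: none
Why: The caesium peroxide anion, a weakly basic α-effect nucleophile, should displace the mesylate by SN2 with inversion, which sets C3 as S and keeps the peroxide masked as a base-stable ketal.

Step 13
Reactants: 22 (4S,5S,7E,9R)-4-[(2-methoxypropan-2-yl)peroxy]-5,7,9-trimethyl-17-phenylheptadeca-1,7-diene
Product: 23 (2R,3R)-2-{(2S,3S)-3-[(2-methoxypropan-2-yl)peroxy]-2-methylhex-5-en-1-yl}-2-methyl-3-[(R)-10-phenyldecan-2-yl]oxirane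
Conditions: D-fructose-derived Shi ketone (30 mol%), Oxone (2KHSO5·KHSO4·K2SO4), K2CO3, Na2B4O7 buffer, Bu4NHSO4, MeCN–dimethoxymethane–H2O, 0 °C
Reagents that add atoms: potassium peroxymonosulfate (active part of Oxone), [K+].[O-]S(=O)(=O)OO
Why: In the Shi epoxidation the chiral dioxirane attacks the electron-rich E-trisubstituted alkene through a spiro transition state on the face that gives the (6R,7R) trans-epoxide, while the monosubstituted allyl alkene and the peroxyketal should stay intact at buffered high pH.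

Step 14
Reactants: 23 (2R,3R)-2-{(2S,3S)-3-[(2-methoxypropan-2-yl)peroxy]-2-methylhex-5-en-1-yl}-2-methyl-3-[(R)-10-phenyldecan-2-yl]oxirane
Product: 25 (1R,2R)-1-[(3S,5S,6S)-6-allyl-3,5-dimethyl-1,2-dioxan-3-yl]-2-methyl-10-phenyldecan-1-ol, via hydroperoxy epoxide 24 (not isolated)
Conditions: CSA (0.2 equiv), H2O (2 equiv), CH2Cl2, 0 °C → rt
Reagents that add atoms: none
Why: CSA and water first hydrolyse the peroxyketal to the free C3 hydroperoxide 24; the protonated epoxide is then opened at its tertiary carbon C6 by the terminal hydroperoxide oxygen from the side opposite the departing oxygen, a borderline SN2 process. The closest known reaction type is the acid-promoted intramolecular exo opening of epoxides by hydroperoxides, which gives 1,2-dioxolanes and 1,2-dioxanes. The single ring (O–O–C3–C4–C5–C6) closes in the 6-exo-tet mode. The new C6 stereocentre is controlled by the epoxide configuration, fixed by the catalyst in step 13, and is transferred with inversion; C7 keeps its configuration and ends as the carbinol. The step needs exo regioselectivity and clean inversion: the six- over seven-membered ring preference and charge stabilisation at tertiary C6 both direct attack there, the neopentyl-like C7 is shielded, and in a non-nucleophilic solvent the tethered hydroperoxide is the only competent nucleophile before C6 can ionise fully.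

Step 15
Reactants: 25 (1R,2R)-1-[(3S,5S,6S)-6-allyl-3,5-dimethyl-1,2-dioxan-3-yl]-2-methyl-10-phenyldecan-1-ol
Product: 26 O-{(1R,2R)-1-[(3S,5S,6S)-6-allyl-3,5-dimethyl-1,2-dioxan-3-yl]-2-methyl-10-phenyldecyl} O-phenyl carbonothioate
Conditions: PhOC(S)Cl, pyridine, DMAP, CH2Cl2, 0 °C → rt
Reagents that add atoms: O-phenyl chlorothionoformate, S=C(Cl)Oc1ccccc1
Why: DMAP-catalysed thioacylation derivatises the hindered C7 alcohol without ever forming its alkoxide, which could fragment across the neighbouring O–O bond.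

Step 16
Reactants: 26 O-{(1R,2R)-1-[(3S,5S,6S)-6-allyl-3,5-dimethyl-1,2-dioxan-3-yl]-2-methyl-10-phenyldecyl} O-phenyl carbonothioate
Product: 27 (3R,5S,6S)-6-allyl-3,5-dimethyl-3-[(R)-2-methyl-10-phenyldecyl]-1,2-dioxane
Conditions: Bu3SnH (neat, about 10 equiv), Et3B, air, 0 °C → rt
Reagents that add atoms: none
Why: In this Barton–McCombie deoxygenation, low-temperature initiation and neat stannane should let hydrogen transfer to the C7 radical outrun its closure onto the adjacent O–O bond, so C7 becomes CH2 with the ring intact.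

Step 17
Reactants: 27 (3R,5S,6S)-6-allyl-3,5-dimethyl-3-[(R)-2-methyl-10-phenyldecyl]-1,2-dioxane
Product: 29 2-{(3S,4S,6R)-4,6-dimethyl-6-[(R)-2-methyl-10-phenyldecyl]-1,2-dioxan-3-yl}acetaldehyde, via ozonide 28 (not isolated)
Conditions: O3, CH2Cl2, −78 °C; then Me2S, −78 °C → rt
Reagents that add atoms: ozone, [O-][O+]=O
Why: Ozonolysis cleaves the terminal alkene far faster than ozone attacks the phenyl ring, and dimethyl sulfide reduces the ozonide but not the dialkyl peroxide; the β-peroxy aldehyde is carried on crude.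

Step 18
Reactants: 29 2-{(3S,4S,6R)-4,6-dimethyl-6-[(R)-2-methyl-10-phenyldecyl]-1,2-dioxan-3-yl}acetaldehyde
Product: 30 2-{(3S,4S,6R)-4,6-dimethyl-6-[(R)-2-methyl-10-phenyldecyl]-1,2-dioxan-3-yl}acetic acid (CNP0342712.1)
Conditions: NaClO2, NaH2PO4, 2-methylbut-2-ene, t-BuOH–H2O, rt
Reagents that add atoms: sodium chlorite, [Na+].[O-]Cl=O
Why: Pinnick oxidation at mildly acidic pH should convert the aldehyde into the acid without base-induced β-elimination of the peroxide or epimerisation at C3.

Compound list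
1 | (S)-3-bromo-2-methylpropan-1-ol | C[C@H](CBr)CO | starting material
2 | (S)-(3-bromo-2-methylpropoxy)(tert-butyl)dimethylsilane | C[C@H](CBr)CO[Si](C)(C)C(C)(C)C | intermediate
3 | (7-bromoheptyl)benzene | BrCCCCCCCc1ccccc1 | starting material
4 | (7-phenylheptyl)magnesium bromide | Br[Mg]CCCCCCCc1ccccc1 | intermediate (not isolated)
5 | tert-butyldimethyl{[(R)-2-methyl-10-phenyldecyl]oxy}silane | C[C@H](CCCCCCCCc1ccccc1)CO[Si](C)(C)C(C)(C)C | intermediate (not isolated)
6 | (R)-2-methyl-10-phenyldecan-1-ol | C[C@H](CCCCCCCCc1ccccc1)CO | intermediate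
7 | ethyl 2-(triphenylphosphoranylidene)propanoate | CCOC(=O)C(C)=P(c1ccccc1)(c1ccccc1)c1ccccc1 | starting material
8 | (R)-2-methyl-10-phenyldecanal | C[C@H](CCCCCCCCc1ccccc1)C=O | intermediate (not isolated)
9 | ethyl (R,E)-2,4-dimethyl-12-phenyldodec-2-enoate | CCOC(=O)/C(C)=C/[C@H](C)CCCCCCCCc1ccccc1 | intermediate
10 | (R,E)-2,4-dimethyl-12-phenyldodec-2-en-1-ol | OC/C(C)=C/[C@H](C)CCCCCCCCc1ccccc1 | intermediate
11 | [(9R,10E)-12-bromo-9,11-dimethyldodec-10-en-1-yl]benzene | BrC/C(C)=C/[C@H](C)CCCCCCCCc1ccccc1 | intermediate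
12 | (R)-4-benzyl-3-propionyloxazolidin-2-one | CCC(=O)N1[C@H](Cc2ccccc2)COC1=O | starting material
13 | sodium (Z)-enolate of 12 | C/C=C(\[O-])N1[C@H](Cc2ccccc2)COC1=O.[Na+] | intermediate (not isolated)
14 | (R)-4-benzyl-3-[(2S,4E,6R)-2,4,6-trimethyl-14-phenyltetradec-4-enoyl]oxazolidin-2-one | C[C@@H](C/C(C)=C/[C@H](C)CCCCCCCCc1ccccc1)C(=O)N1[C@H](Cc2ccccc2)COC1=O | intermediate
15 | (2S,4E,6R)-2,4,6-trimethyl-14-phenyltetradec-4-en-1-ol | C[C@@H](C/C(C)=C/[C@H](C)CCCCCCCCc1ccccc1)CO | intermediate
16 | (2S,4E,6R)-2,4,6-trimethyl-14-phenyltetradec-4-enal | C[C@@H](C/C(C)=C/[C@H](C)CCCCCCCCc1ccccc1)C=O | intermediate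
17 | (4R,5S,7E,9R)-5,7,9-trimethyl-17-phenylheptadeca-1,7-dien-4-yl diisopinocampheylborinate (isopinocampheyl groups from (−)-α-pinene) | C[C@@H](C/C(C)=C/[C@H](C)CCCCCCCCc1ccccc1)[C@H](OB([C@@H]1[C@@H](C)[C@@H]2C[C@H](C1)C2(C)C)[C@@H]1[C@@H](C)[C@@H]2C[C@H](C1)C2(C)C)CC=C | intermediate (not isolated)
18 | (4R,5S,7E,9R)-5,7,9-trimethyl-17-phenylheptadeca-1,7-dien-4-ol | C[C@@H](C/C(C)=C/[C@H](C)CCCCCCCCc1ccccc1)[C@H](O)CC=C | intermediate
19 | (4R,5S,7E,9R)-5,7,9-trimethyl-17-phenylheptadeca-1,7-dien-4-yl methanesulfonate | C[C@@H](C/C(C)=C/[C@H](C)CCCCCCCCc1ccccc1)[C@H](OS(C)(=O)=O)CC=C | intermediate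
20 | 2,3-dimethylbut-2-ene | CC(C)=C(C)C | starting material
21 | 2-methoxyprop-2-yl hydroperoxide | COC(C)(C)OO | intermediate
22 | (4S,5S,7E,9R)-4-[(2-methoxypropan-2-yl)peroxy]-5,7,9-trimethyl-17-phenylheptadeca-1,7-diene | C[C@@H](C/C(C)=C/[C@H](C)CCCCCCCCc1ccccc1)[C@@H](OOC(C)(C)OC)CC=C | intermediate
23 | (2R,3R)-2-{(2S,3S)-3-[(2-methoxypropan-2-yl)peroxy]-2-methylhex-5-en-1-yl}-2-methyl-3-[(R)-10-phenyldecan-2-yl]oxirane | C[C@H](CCCCCCCCc1ccccc1)[C@H]1O[C@]1(C)C[C@H](C)[C@H](CC=C)OOC(C)(C)OC | intermediate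
24 | (2R,3R)-2-[(2S,3S)-3-hydroperoxy-2-methylhex-5-en-1-yl]-2-methyl-3-[(R)-10-phenyldecan-2-yl]oxirane | C[C@H](CCCCCCCCc1ccccc1)[C@H]1O[C@]1(C)C[C@H](C)[C@H](CC=C)OO | intermediate (not isolated)
25 | (1R,2R)-1-[(3S,5S,6S)-6-allyl-3,5-dimethyl-1,2-dioxan-3-yl]-2-methyl-10-phenyldecan-1-ol | C[C@H](CCCCCCCCc1ccccc1)[C@@H](O)[C@]1(C)C[C@H](C)[C@H](CC=C)OO1 | intermediate
26 | O-{(1R,2R)-1-[(3S,5S,6S)-6-allyl-3,5-dimethyl-1,2-dioxan-3-yl]-2-methyl-10-phenyldecyl} O-phenyl carbonothioate | C[C@H](CCCCCCCCc1ccccc1)[C@@H](OC(=S)Oc1ccccc1)[C@]1(C)C[C@H](C)[C@H](CC=C)OO1 | intermediate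
27 | (3R,5S,6S)-6-allyl-3,5-dimethyl-3-[(R)-2-methyl-10-phenyldecyl]-1,2-dioxane | C[C@H](CCCCCCCCc1ccccc1)C[C@]1(C)C[C@H](C)[C@H](CC=C)OO1 | intermediate
28 | 1,2,4-trioxolane (ozonide) of the allyl group of 27, mixture at the trioxolane carbon | C[C@H](CCCCCCCCc1ccccc1)C[C@]1(C)C[C@H](C)[C@H](CC2OCOO2)OO1 | intermediate (not isolated)
29 | 2-{(3S,4S,6R)-4,6-dimethyl-6-[(R)-2-methyl-10-phenyldecyl]-1,2-dioxan-3-yl}acetaldehyde | C[C@H](CCCCCCCCc1ccccc1)C[C@]1(C)C[C@H](C)[C@H](CC=O)OO1 | intermediate
30 | 2-{(3S,4S,6R)-4,6-dimethyl-6-[(R)-2-methyl-10-phenyldecyl]-1,2-dioxan-3-yl}acetic acid | C[C@H](CCCCCCCCc1ccccc1)C[C@]1(C)C[C@H](C)[C@H](CC(=O)O)OO1 | target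

Total step count: 18. Longest linear sequence: 17 steps (steps 1–10 and 12–18, from 1 to 30); step 11 is a one-step side branch.

Steps most likely to fail

Step 12. Bimolecular substitution at the β-branched secondary mesylate is slow, so base-induced elimination toward the allylic C2 hydrogens (or toward C4) may outrun it, and any ionisation would erode the inversion at C3. The fallback brings the peroxide in at C6 first and closes the C3–O bond intramolecularly; it sets out from mesylate 19 and comes back to the route at 25.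
- Shi epoxidation of 19 with the reagents of step 13 should give (2S,3R)-2-methyl-1-{(2R,3R)-2-methyl-3-[(R)-10-phenyldecan-2-yl]oxiran-2-yl}hex-5-en-3-yl methanesulfonate F1.
- Ethereal H2O2 with catalytic H3PMo12O40 should open the epoxide at tertiary C6 with inversion, giving (4R,5S,7S,8R,9R)-7-hydroperoxy-8-hydroxy-5,7,9-trimethyl-17-phenylheptadec-1-en-4-yl methanesulfonate F2.
- One equivalent of KOt-Bu with 18-crown-6 in THF at 0 °C should then let the peroxide anion displace the C3 mesylate (6-exo-tet, inversion), giving 25 directly.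

Step 14. Acid may ionise the tertiary epoxide carbon before the hydroperoxide arrives, which would open the way to hydride migration from C7 (epoxide-to-ketone rearrangement) or to loss of the C6 configuration; acid-induced rearrangement of the secondary hydroperoxide is a second drain. The fallback closes the same C6–O bond by electrophilic activation of the alkene; it sets out from 22 and comes back at 27.
- Aqueous acetic acid in THF should free (4S,5S,7E,9R)-4-hydroperoxy-5,7,9-trimethyl-17-phenylheptadeca-1,7-diene F3.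
- N-Iodosuccinimide in CH2Cl2 at 0 °C should form the iodonium ion on the more electron-rich trisubstituted alkene and close the ring by 6-exo attack at C6, giving (3S,5S,6S)-6-allyl-3-[(1R,2R)-1-iodo-2-methyl-10-phenyldecyl]-3,5-dimethyl-1,2-dioxane F4.
- C6 would then rest on a chair-like transition state (C4 methyl and the C7 branch equatorial, C3 allyl axial), which favours the needed isomer without catalyst control; any C6 epimer would be removed by chromatography.
- Neat Bu3SnH with Et3B and air should reduce the C–I bond to give 27, with the same radical risk as step 16.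

Step 16. The C7 radical may attack the neighbouring O–O bond intramolecularly, closing an epoxide and cleaving the peroxide, faster than it takes hydrogen from the stannane; stannyl radicals may also attack the peroxide. The fallback avoids any C7 oxygen and introduces the allyl group last; it sets out from alcohol 15 and comes back at 27.
- Mukaiyama–Isayama peroxidation (Co(thd)2, O2, Et3SiH) of the trisubstituted alkene should give (2S,6R)-2,4,6-trimethyl-14-phenyl-4-[(triethylsilyl)peroxy]tetradecan-1-ol F5 as both epimers at the peroxide carbon.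
- TEMPO and PhI(OAc)2 should oxidise it to (2S,6R)-2,4,6-trimethyl-14-phenyl-4-[(triethylsilyl)peroxy]tetradecanal F6.
- p-TsOH in methanol should remove the silyl group and close the hydroperoxy aldehyde to (4S)-3-methoxy-4,6-dimethyl-6-[(R)-2-methyl-10-phenyldecyl]-1,2-dioxane F7.
- Allyltrimethylsilane with TiCl4 in CH2Cl2 at −78 °C should add allyl to the ring peroxycarbenium ion, with axial attack favouring the 3,4-cis isomer, and give 27 after chromatographic removal of the C6 and C3 epimers.

Further compounds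
F1 | step 12 | (2S,3R)-2-methyl-1-{(2R,3R)-2-methyl-3-[(R)-10-phenyldecan-2-yl]oxiran-2-yl}hex-5-en-3-yl methanesulfonate | C[C@H](CCCCCCCCc1ccccc1)[C@H]1O[C@]1(C)C[C@H](C)[C@@H](CC=C)OS(C)(=O)=O
F2 | step 12 | (4R,5S,7S,8R,9R)-7-hydroperoxy-8-hydroxy-5,7,9-trimethyl-17-phenylheptadec-1-en-4-yl methanesulfonate | C[C@H](CCCCCCCCc1ccccc1)[C@@H](O)[C@@](C)(OO)C[C@H](C)[C@@H](CC=C)OS(C)(=O)=O
F3 | step 14 | (4S,5S,7E,9R)-4-hydroperoxy-5,7,9-trimethyl-17-phenylheptadeca-1,7-diene | C[C@@H](C/C(C)=C/[C@H](C)CCCCCCCCc1ccccc1)[C@@H](OO)CC=C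
F4 | step 14 | (3S,5S,6S)-6-allyl-3-[(1R,2R)-1-iodo-2-methyl-10-phenyldecyl]-3,5-dimethyl-1,2-dioxane | C[C@H](CCCCCCCCc1ccccc1)[C@@H](I)[C@]1(C)C[C@H](C)[C@H](CC=C)OO1
F5 | step 16 | (2S,6R)-2,4,6-trimethyl-14-phenyl-4-[(triethylsilyl)peroxy]tetradecan-1-ol (both C4 epimers) | C[C@@H](CC(C)(OO[Si](CC)(CC)CC)C[C@H](C)CCCCCCCCc1ccccc1)CO
F6 | step 16 | (2S,6R)-2,4,6-trimethyl-14-phenyl-4-[(triethylsilyl)peroxy]tetradecanal (both C4 epimers) | C[C@@H](CC(C)(OO[Si](CC)(CC)CC)C[C@H](C)CCCCCCCCc1ccccc1)C=O
F7 | step 16 | (4S)-3-methoxy-4,6-dimethyl-6-[(R)-2-methyl-10-phenyldecyl]-1,2-dioxane (epimers at C3 and C6) | COC1OOC(C)(C[C@H](C)CCCCCCCCc2ccccc2)C[C@@H]1C
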